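**Plan**
- Retrosynthesis: the O–Si bond at the C6 carbinol is cut first. The three pyranone bonds C4a–C4, C4–C3 and O1–C2 are then cut together, giving 2-iodo-5-methoxyresorcinol, carbon monoxide and a nine-carbon alkynyl ester. Last, the propargylic C7–C8 bond of the alkyne (epoxide plus acetylide) and the aryl C–I bond are cut.
- Enabling feature: chromone C4 is a single carbonyl carbon between C4a of the benzene ring and the C3=C2 unit, and C2 carries both ring oxygen O1 and the side chain. The pyranone ring therefore maps onto aryl iodide, CO and terminal alkyne. The iodide lies on the mirror axis of the resorcinol, so both hydroxyls are equivalent.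
- Forward: the chain is built first (epoxidation, resolution, alkynylation, O-silylation, C-desilylation). The arene is iodinated by directed metalation. The pyranone ring is then annulated onto the preformed benzene ring as the only ring-forming event, and desilylation ends the route.
- Stereochemistry: the single stereocentre (C6, R) comes from a hydrolytic kinetic resolution of the terminal epoxide. The acetylide attacks the CH2 terminus, so the C6–O bond is never broken.

Key step: step 9

Assumption: the (R,R)-cobalt salen catalyst is taken to leave the (R)-epoxide unreacted, as it does with other monoalkyl oxiranes. The sense would be checked on compound 3, and the antipodal catalyst used if it proved opposite.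

**Route**

Step 1
Reactants: 1 methyl hept-6-enoate
Product: 2 methyl 5-(oxiran-2-yl)pentanoate (racemic)
Conditions: mCPBA, CH2Cl2, 0 °C → rt
Reagents that add atoms: mCPBA (3-chloroperoxybenzoic acid), O=C(OO)c1cccc(Cl)c1
Why: Prilezhaev epoxidation of an unactivated terminal alkene by a peracid should proceed cleanly, with the methyl ester inert.

Step 2
Reactants: 2 methyl 5-(oxiran-2-yl)pentanoate (racemic)
Product: 3 methyl 5-[(2R)-oxiran-2-yl]pentanoate
Conditions: (R,R)-(salen)Co(OAc) (0.5 mol %) [salen = N,N′-bis(3,5-di-tert-butylsalicylidene)cyclohexane-1,2-diamine dianion], H2O (0.55 equiv), THF, 0 °C → rt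
Reagents that add atoms: none
Why: In the Jacobsen hydrolytic kinetic resolution the chiral cobalt salen complex should hydrolyse the (S)-epoxide selectively to the diol, leaving the (R)-epoxide that carries the future C6 stereocentre.

Step 3
Reactants: 3 methyl 5-[(2R)-oxiran-2-yl]pentanoate; 4 ethynyltrimethylsilane
Product: 6 methyl (6R)-6-hydroxy-9-(trimethylsilyl)non-8-ynoate, via lithium (trimethylsilyl)acetylide 5 (not isolated)
Conditions: n-BuLi, THF, −78 °C; BF3·OEt2; then 3, −78 °C; aq NH4Cl
Reagents that add atoms: none
Why: In this Yamaguchi–Hirao alkynylation the BF3-activated epoxide should be opened by the acetylide at the unhindered CH2 terminus in SN2 fashion, faster at −78 °C than acylation by the ester, so the C6 configuration is retained.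

Step 4
Reactants: 6 methyl (6R)-6-hydroxy-9-(trimethylsilyl)non-8-ynoate
Product: 7 methyl (6R)-6-[(tert-butyldimethylsilyl)oxy]-9-(trimethylsilyl)non-8-ynoate
Conditions: TBSCl, imidazole, DMF, rt
Reagents that add atoms: TBSCl (tert-butylchlorodimethylsilane), CC(C)(C)[Si](C)(C)Cl
Why: Imidazole-promoted silylation of a secondary alcohol is reliable and masks the carbinol against carbonylation and elimination later.

Step 5
Reactants: 7 methyl (6R)-6-[(tert-butyldimethylsilyl)oxy]-9-(trimethylsilyl)non-8-ynoate
Product: 8 methyl (6R)-6-[(tert-butyldimethylsilyl)oxy]non-8-ynoate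
Conditions: K2CO3 (0.2 equiv), MeOH, rt
Reagents that add atoms: none
Why: Methoxide-mediated protodesilylation removes only the alkynyl silane, since the silyl ether is stable to it and exchange at the methyl ester in methanol is degenerate.

Step 6
Reactants: 9 5-methoxybenzene-1,3-diol
Product: 10 1-methoxy-3,5-bis(methoxymethoxy)benzene
Conditions: MOMCl, i-Pr2NEt, CH2Cl2, 0 °C → rt
Reagents that add atoms: MOMCl (chloromethyl methyl ether), COCCl
Why: Base-mediated O-alkylation of both phenols installs two acetal groups that direct the following metalation.

Step 7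
Reactants: 10 1-methoxy-3,5-bis(methoxymethoxy)benzene
Product: 12 2-iodo-5-methoxy-1,3-bis(methoxymethoxy)benzene, via aryllithium 11 (not isolated)
Conditions: n-BuLi, TMEDA, THF, 0 °C; I2, −78 °C → rt
Reagents that add atoms: iodine, II
Why: In this directed ortho-metalation the C–H flanked by two chelating methoxymethoxy groups should be lithiated in preference to the sites next to the weaker methoxy director, and iodinolysis fixes iodine there.

Step 8
Reactants: 12 2-iodo-5-methoxy-1,3-bis(methoxymethoxy)benzene
Product: 13 2-iodo-5-methoxybenzene-1,3-diol
Conditions: HCl (in MeOH), rt, dark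
Reagents that add atoms: none
Why: Acid-catalysed acetal exchange with methanol should release both phenols under conditions mild enough to keep the aryl iodide.

Step 9
Reactants: 13 2-iodo-5-methoxybenzene-1,3-diol; 14 carbon monoxide; 8 methyl (6R)-6-[(tert-butyldimethylsilyl)oxy]non-8-ynoate
Product: 17 methyl (6R)-6-[(tert-butyldimethylsilyl)oxy]-7-(5-hydroxy-7-methoxy-4-oxo-4H-chromen-2-yl)heptanoate, via ynone 15 (not isolated), via enaminone 16 (not isolated)
Conditions: PdCl2(dppf) (5 mol %) [dppf = 1,1′-bis(diphenylphosphino)ferrocene], CO (10 bar), Et2NH, 80 °C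
Reagents that add atoms: carbon monoxide (compound 14), [C-]#[O+]
Why: Zerovalent palladium formed in situ from PdCl2(dppf) should insert into the C–I bond of 13, CO insertion gives the aroylpalladium species, and copper-free alkynylation by 8 with reductive elimination forms C4a–C4 and C4–C3 in ynone 15. Diethylamine then adds in conjugate fashion to give enaminone 16, and a flanking phenol displaces the amine at C2 by addition–elimination, closing the pyranone ring (O1–C2) in a net 6-endo mode. The closest known reaction type is the palladium-catalysed carbonylative Sonogashira coupling–cyclisation of 2-iodophenols with terminal alkynes to chromones and flavones. No stereocentre is created, and the C6 stereocentre, the silyl ether and the methyl ester are spectators under the amine base. The step needs chromone formation over aurone, benzofuran and amide formation: CO pressure and the absence of copper disfavour direct alkynylation, the doubly ortho-substituted aroylpalladium resists aminolysis, and the enaminone pathway enforces six-membered closure. Because the iodide lies on the symmetry axis of 13, either hydroxyl may close the ring and the other becomes the hydrogen-bonded 5-OH, so no regiochemical question arises.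

Step 10
Reactants: 17 methyl (6R)-6-[(tert-butyldimethylsilyl)oxy]-7-(5-hydroxy-7-methoxy-4-oxo-4H-chromen-2-yl)heptanoate
Product: 18 Penithochromone O, methyl (6R)-6-hydroxy-7-(5-hydroxy-7-methoxy-4-oxo-4H-chromen-2-yl)heptanoate
Conditions: HF·pyridine, THF/pyridine, 0 °C → rt
Reagents that add atoms: none
Why: Fluoride-driven cleavage of the silyl ether under mildly acidic conditions should free the carbinol without the base-induced β-elimination toward a 2-alkenylchromone and without touching the ester or the stereocentre.

**Compound list**
1 | methyl hept-6-enoate | COC(=O)CCCCC=C | starting material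
2 | methyl 5-(oxiran-2-yl)pentanoate (racemic) | COC(=O)CCCCC1CO1 | intermediate
3 | methyl 5-[(2R)-oxiran-2-yl]pentanoate | COC(=O)CCCC[C@@H]1CO1 | intermediate
4 | ethynyltrimethylsilane | C#C[Si](C)(C)C | starting material
5 | lithium (trimethylsilyl)acetylide | [Li]C#C[Si](C)(C)C | intermediate (not isolated)
6 | methyl (6R)-6-hydroxy-9-(trimethylsilyl)non-8-ynoate | COC(=O)CCCC[C@@H](O)CC#C[Si](C)(C)C | intermediate
7 | methyl (6R)-6-[(tert-butyldimethylsilyl)oxy]-9-(trimethylsilyl)non-8-ynoate | COC(=O)CCCC[C@@H](O[Si](C)(C)C(C)(C)C)CC#C[Si](C)(C)C | intermediate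
8 | methyl (6R)-6-[(tert-butyldimethylsilyl)oxy]non-8-ynoate | COC(=O)CCCC[C@@H](O[Si](C)(C)C(C)(C)C)CC#C | intermediate
9 | 5-methoxybenzene-1,3-diol | COc1cc(O)cc(O)c1 | starting material
10 | 1-methoxy-3,5-bis(methoxymethoxy)benzene | COCOc1cc(OC)cc(OCOC)c1 | intermediate
11 | [4-methoxy-2,6-bis(methoxymethoxy)phenyl]lithium | [Li]c1c(OCOC)cc(OC)cc1OCOC | intermediate (not isolated)
12 | 2-iodo-5-methoxy-1,3-bis(methoxymethoxy)benzene | COCOc1cc(OC)cc(OCOC)c1I | intermediate
13 | 2-iodo-5-methoxybenzene-1,3-diol | COc1cc(O)c(I)c(O)c1 | intermediate
14 | carbon monoxide | [C-]#[O+] | starting material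
15 | methyl (6R)-6-[(tert-butyldimethylsilyl)oxy]-10-(2,6-dihydroxy-4-methoxyphenyl)-10-oxodec-8-ynoate | COC(=O)CCCC[C@@H](O[Si](C)(C)C(C)(C)C)CC#CC(=O)c1c(O)cc(OC)cc1O | intermediate (not isolated)
16 | methyl (6R,8E)-6-[(tert-butyldimethylsilyl)oxy]-8-(diethylamino)-10-(2,6-dihydroxy-4-methoxyphenyl)-10-oxodec-8-enoate | COC(=O)CCCC[C@@H](O[Si](C)(C)C(C)(C)C)C/C(=C\C(=O)c1c(O)cc(OC)cc1O)N(CC)CC | intermediate (not isolated)
17 | methyl (6R)-6-[(tert-butyldimethylsilyl)oxy]-7-(5-hydroxy-7-methoxy-4-oxo-4H-chromen-2-yl)heptanoate | COC(=O)CCCC[C@@H](O[Si](C)(C)C(C)(C)C)Cc1cc(=O)c2c(O)cc(OC)cc2o1 | intermediate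
18 | Penithochromone O, methyl (6R)-6-hydroxy-7-(5-hydroxy-7-methoxy-4-oxo-4H-chromen-2-yl)heptanoate | COC(=O)CCCC[C@@H](O)Cc1cc(=O)c2c(O)cc(OC)cc2o1 | target

**Step count**
Total: 10 steps. Longest linear sequence: 7 steps (steps 1–5, 9 and 10). Steps 6–8 run in parallel.

**Steps most likely to fail**

1. Step 9. The aroylpalladium species may be captured by diethylamine (aminocarbonylation). Alkynylation may occur without CO insertion and be followed by five-membered closure to a benzofuran. Oxidative addition to the phenoxide-rich, doubly ortho-substituted iodide may be slow. The fallback separates ynone formation from ring closure and keeps the phenols masked. It sets out from 12, 14 and 8. Carbonylative Sonogashira coupling with PdCl2(PPh3)2, Et3N and CO in THF at 40 °C, with a tertiary amine that cannot form an amide, should give the ynone methyl (6R)-6-[(tert-butyldimethylsilyl)oxy]-10-[4-methoxy-2,6-bis(methoxymethoxy)phenyl]-10-oxodec-8-ynoate F1. Diethylamine in ethanol at rt should convert it into the enaminone methyl (6R,8E)-6-[(tert-butyldimethylsilyl)oxy]-8-(diethylamino)-10-[4-methoxy-2,6-bis(methoxymethoxy)phenyl]-10-oxodec-8-enoate F2. HCl in methanol should then remove both acetals, close the pyranone with loss of diethylamine and cleave the silyl ether. The fallback comes back to the route at 18.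

2. Step 3. The acetylide may acylate at the methyl ester to give an ynone, or the Lewis acid may rearrange the epoxide before it is opened. The fallback masks the ester as its carboxylate and uses no Lewis acid. It sets out from 3. LiOH in THF/H2O at 0 °C should give lithium 5-[(2R)-oxiran-2-yl]pentanoate F3. LiC≡CH·H2NCH2CH2NH2 in DMSO at rt, followed by acidification, should open the epoxide at the terminus to give (6R)-6-hydroxynon-8-ynoic acid F4. MeI and KHCO3 in DMF should give methyl (6R)-6-hydroxynon-8-ynoate F5. TBSCl and imidazole in DMF then bring the sequence back to the route at 8.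

3. Step 8. Ipso-protonation of the very electron-rich ring under acid may cause loss of iodine, and the free iodoresorcinol may oxidise in air. The fallback installs iodine by electrophilic substitution and uses no protecting groups or acid. It sets out from 9. Treatment with I2 and NaHCO3 in H2O/THF at 0 °C should iodinate kinetically at the position between the two hydroxyls, by analogy with resorcinol, although this regiochemistry is less secure than that of the metalation. It comes back to the route at 13 and makes no compound outside the list (F0).

**Further compounds**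
F1 | step 9 | methyl (6R)-6-[(tert-butyldimethylsilyl)oxy]-10-[4-methoxy-2,6-bis(methoxymethoxy)phenyl]-10-oxodec-8-ynoate | COC(=O)CCCC[C@@H](O[Si](C)(C)C(C)(C)C)CC#CC(=O)c1c(OCOC)cc(OC)cc1OCOC
F2 | step 9 | methyl (6R,8E)-6-[(tert-butyldimethylsilyl)oxy]-8-(diethylamino)-10-[4-methoxy-2,6-bis(methoxymethoxy)phenyl]-10-oxodec-8-enoate | COC(=O)CCCC[C@@H](O[Si](C)(C)C(C)(C)C)C/C(=C\C(=O)c1c(OCOC)cc(OC)cc1OCOC)N(CC)CC
F3 | step 3 | lithium 5-[(2R)-oxiran-2-yl]pentanoate | [Li+].[O-]C(=O)CCCC[C@@H]1CO1
F4 | step 3 | (6R)-6-hydroxynon-8-ynoic acid | OC(=O)CCCC[C@@H](O)CC#C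
F5 | step 3 | methyl (6R)-6-hydroxynon-8-ynoate | COC(=O)CCCC[C@@H](O)CC#C
F0 | step 8 | none | none
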